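**Plan**

1. Locants: ring C1 (oxirane CH), C2=C3, C4 (bears C15H2OH)=C5, C6 (lactone O–CH), C7, C8 (ester O–CH), C9H2, C10 (oxirane C with CH3-14); lactone C11(=C13H2)–C12(=O)–O–C6.
2. Cuts, in retrosynthetic order: the C8–O acyl bond (side chain = (Z)-2-(hydroxymethyl)but-2-enoate) and C11=C13; then C1–C10 together with C1–O of the oxirane, back to an acyclic keto sulfonium salt; then C3–C4 (Stille), the C12 and C10 carbonyls (from two terminal alkenes), C5–C6 (alkynyl ketone) and C7–C8 (aldol).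
3. Forward: an Evans aldol builds C6–C10 with C11/C12 as an allyl group; alkynylation, reduction and trans-hydroalumination add C4, C5, C15; oxidative cleavage gives the C10 ketone and the cis-fused butyrolactone; a Stille coupling adds C1–C3; one base-mediated event then closes the ten-membered carbocycle and the oxirane; methylenation and acylation finish.
4. Enabling feature: C1 is allylic to the C2=C3–C4=C5 diene (acidic S+–CH2, ylide carbon) and C10 is a methyl ketone carbon 1,3 to the C8 oxygen; the cis-fused lactone on C6/C7 and the two in-ring cis alkenes hold both chain ends on one face.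
5. Stereochemistry: C7/C8 from the (R)-benzyloxazolidinone syn-aldol; C6 from catalyst-controlled Noyori reduction; C4=C5 and C2=C3 geometry from trans-hydroalumination/iodination and a Z-stannane; C1/C10 in the ring closure, under control of the lactone-templated ring and C8–OSiEt3; side-chain geometry from (Z)-2-iodobut-2-en-1-ol.

Key step: step 13

Remark: silane 10 is taken as a purchasable reagent, and the germacrane-type locants of line 1 are used in the names of the macrocycles.

**Route**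

Step 1
Reactants: 1 3-methylbut-3-en-1-ol
Product: 2 3-methylbut-3-enal
Conditions: Dess–Martin periodinane, NaHCO3, CH2Cl2, 0 °C; cold solution used at once
Reagents that add atoms: none
Why: Dess–Martin oxidation under bicarbonate buffer should give the β,γ-unsaturated aldehyde without migration of the double bond into conjugation.

Step 2
Reactants: 3 (4R)-4-benzyl-1,3-oxazolidin-2-one; 4 pent-4-enoyl chloride
Product: 5 (4R)-4-benzyl-3-(pent-4-enoyl)-1,3-oxazolidin-2-one
Conditions: Et3N, DMAP (cat.), CH2Cl2, 0 °C → rt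
Reagents that add atoms: none
Why: DMAP-catalysed N-acylation of an oxazolidinone by an acid chloride is a standard entry to Evans imides.

Step 3
Reactants: 5 (4R)-4-benzyl-3-(pent-4-enoyl)-1,3-oxazolidin-2-one; 2 3-methylbut-3-enal
Product: 7 (4R)-4-benzyl-3-[(2R,3S)-3-hydroxy-5-methyl-2-(prop-2-en-1-yl)hex-5-enoyl]-1,3-oxazolidin-2-one, via dibutylboron enolate 6 (not isolated)
Conditions: Bu2BOTf, i-Pr2NEt, CH2Cl2, −78 → 0 °C; then 2, −78 → 0 °C; then pH 7 buffer, MeOH, H2O2, 0 °C
Reagents that add atoms: none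
Why: Evans syn-aldol, in which the Z boron enolate reacts through a chair (Zimmerman–Traxler) transition state on the face away from the benzyl group and so sets C7 and C8 together.

Step 4
Reactants: 7 the aldol imide
Product: 8 (2R,3S)-3-hydroxy-N-methoxy-N,5-dimethyl-2-(prop-2-en-1-yl)hex-5-enamide
Conditions: MeNH(OMe)·HCl, AlMe3, CH2Cl2, −10 → 0 °C; aq. Rochelle salt
Reagents that add atoms: N,O-dimethylhydroxylamine hydrochloride, CNOC.Cl
Why: Aluminium-amide transamination to the Weinreb amide is assisted by the free β-hydroxyl and should release the auxiliary without retro-aldol or epimerisation.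

Step 5
Reactants: 8 the hydroxy Weinreb amide
Product: 9 (2R,3S)-N-methoxy-N,5-dimethyl-2-(prop-2-en-1-yl)-3-[(triethylsilyl)oxy]hex-5-enamide
Conditions: TESCl, imidazole, CH2Cl2, 0 °C → rt
Reagents that add atoms: chlorotriethylsilane, CC[Si](Cl)(CC)CC
Why: Routine silylation gives an ether that is a poor leaving group β to the later C10 ketone and can be removed late with buffered fluoride.

Step 6
Reactants: 9 the silylated Weinreb amide; 10 tert-butyl(diphenyl)(prop-2-yn-1-yloxy)silane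
Product: 12 (5R,6S)-1-[(tert-butyldiphenylsilyl)oxy]-8-methyl-5-(prop-2-en-1-yl)-6-[(triethylsilyl)oxy]non-8-en-2-yn-4-one, via lithium acetylide 11 (not isolated)
Conditions: 10, n-BuLi, THF, −78 °C; then 9, −78 → −20 °C; aq. NH4Cl
Reagents that add atoms: none
Why: Weinreb ketone synthesis, in which the acetylide adds once to a chelated tetrahedral adduct that collapses to the alkynyl ketone only on work-up.

Step 7
Reactants: 12 the alkynyl ketone
Product: 13 (4R,5S,6S)-1-[(tert-butyldiphenylsilyl)oxy]-8-methyl-5-(prop-2-en-1-yl)-6-[(triethylsilyl)oxy]non-8-en-2-yn-4-ol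
Conditions: Ru(p-cymene)[(R,R)-TsDPEN] (amido complex, cat.), i-PrOH, rt
Reagents that add atoms: none
Why: Noyori asymmetric transfer hydrogenation of alkynyl ketones is catalyst-controlled, so the (R,R) catalyst should give the (4R) carbinol (C6) under base-free conditions that spare the α-stereocentre and the isolated alkenes.

Step 8
Reactants: 13 the propargylic alcohol
Product: 15 (2Z,4R,5S,6S)-1-[(tert-butyldiphenylsilyl)oxy]-2-iodo-8-methyl-5-(prop-2-en-1-yl)-6-[(triethylsilyl)oxy]nona-2,8-dien-4-ol, via cyclic vinylalanate 14 (not isolated)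
Conditions: Red-Al, THF, −20 → 0 °C; then I2, THF, −78 → 0 °C
Reagents that add atoms: iodine, II
Why: Hydroxyl-directed trans-hydroalumination puts aluminium on the alkyne carbon distal to the carbinol and iodinolysis retains configuration, so iodine ends cis to C6 and the C4=C5 geometry is fixed.

Step 9
Reactants: 15 the iodo dienol
Product: 17 (4S,5R)-5-{(1Z)-3-[(tert-butyldiphenylsilyl)oxy]-2-iodoprop-1-en-1-yl}-4-{(1S)-3-oxo-1-[(triethylsilyl)oxy]butyl}oxolan-2-one, via keto lactol 16 (not isolated)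
Conditions: OsO4 (cat.), NaIO4, 2,6-lutidine, dioxane/H2O, rt; then PhI(OAc)2, TEMPO (cat.), CH2Cl2, rt
Reagents that add atoms: osmium tetroxide (catalytic oxygen carrier), O=[Os](=O)(=O)=O; sodium periodate (terminal oxygen source), [Na+].[O-]I(=O)(=O)=O
Why: Lemieux–Johnson cleavage should attack the two terminal alkenes far faster than the hindered iodoalkene, the C12 aldehyde is trapped by the C6 hydroxyl as a lactol, and TEMPO/PhI(OAc)2 oxidation then gives the lactone, cis-fused because C6 and C7 are already set.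

Step 10
Reactants: 18 prop-2-yn-1-ol
Product: 20 (2Z)-3-(tributylstannyl)prop-2-en-1-ol, via cyclic vinylalanate 19 (not isolated)
Conditions: LiAlH4, THF, 0 °C → rt; then Bu3SnOTf, −78 °C → rt
Reagents that add atoms: tributyltin trifluoromethanesulfonate, CCCC[Sn](CCCC)(CCCC)OS(=O)(=O)C(F)(F)F
Why: trans-Hydroalumination of the propargylic alcohol followed by aluminium-to-tin exchange with retention should give the Z alkenylstannane.

Step 11
Reactants: 17 the keto lactone iodoalkene; 20 (2Z)-3-(tributylstannyl)prop-2-en-1-ol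
Product: 21 (4S,5S)-5-[(1E,3Z)-2-{[(tert-butyldiphenylsilyl)oxy]methyl}-5-hydroxypenta-1,3-dien-1-yl]-4-{(1S)-3-oxo-1-[(triethylsilyl)oxy]butyl}oxolan-2-one
Conditions: Pd(PPh3)4 (cat.), CuTC (copper thiophene-2-carboxylate, C5H3CuO2S), DMF, 0 °C → rt, dark
Reagents that add atoms: none
Why: Copper-assisted Stille coupling retains configuration at both alkenyl partners, giving the C3–C4 bond with C3 cis to C6 and the cis C2=C3 bond, while ketone, lactone and silyl ethers are inert.

Step 12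
Reactants: 21 the dienol
Product: 23 1-[(2Z,4E)-4-{[(tert-butyldiphenylsilyl)oxy]methyl}-5-[(2S,3S)-5-oxo-3-{(1S)-3-oxo-1-[(triethylsilyl)oxy]butyl}oxolan-2-yl]penta-2,4-dien-1-yl]thiolan-1-ium tetrafluoroborate, via allylic bromide 22 (not isolated)
Conditions: CBr4, PPh3, 2,6-lutidine, CH2Cl2, −40 °C; then tetrahydrothiophene, NaBF4, CH2Cl2/H2O, rt
Reagents that add atoms: tetrahydrothiophene, C1CCSC1; sodium tetrafluoroborate, [Na+].F[B-](F)(F)F
Why: Appel bromination of the primary allylic alcohol at low temperature, S-alkylation of the sulfide at the primary allylic carbon and anion exchange should give a sulfonium salt with a non-nucleophilic counter-ion.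

Step 13
Reactants: 23 the sulfonium tetrafluoroborate
Product: 26 (1R,2Z,4E,6S,7S,8S,10S)-15-[(tert-butyldiphenylsilyl)oxy]-1,10-epoxy-8-[(triethylsilyl)oxy]germacra-2,4-dien-6,12-olide, via sulfonium ylide 24 (not isolated), via betaine 25 (not isolated)
Conditions: Cs2CO3, MeCN/t-BuOH, 0.002 M (slow addition of 23), 0 °C → rt
Reagents that add atoms: none
Why: Proposed new method: Cs2CO3 reversibly deprotonates the allylic S–CH2 of 23 (far more acidic than the ketone or lactone α-CH), the ylide carbon C1 adds to the C10 ketone to give the betaine, and the C10 alkoxide displaces tetrahydrothiophene from C1 with inversion, so that the C1–C10 and C1–O bonds arise in one operation. The closest known reaction type is the Corey–Chaykovsky epoxidation of ketones by allylic sulfonium ylides to vinyl oxiranes, known intermolecularly and for closure of common rings but not for a ten-membered carbocycle. The carbocycle closes by 10-exo-trig addition to the carbonyl and the oxirane by 3-exo-tet displacement. Cyclisation rather than oligomerisation should be favoured by high dilution and by the substrate, in which the cis-fused lactone carries both chains on one face and the two cis alkenes turn C1 back towards C10. C10 should be set by attack on the ketone face that gives the 1,3-anti relation to C8–OSiEt3 (C=O and C8–O dipoles opposed), and C1 then follows because only the anti-periplanar betaine with C2 and C9 gauche fits the ring, which gives the cis-oxirane (H-1 and CH3-14 cis) of the target. The step needs attack through C1 rather than C3 or C5 of the ylide and no loss of the C6 carboxylate or the C8 silyloxy group by elimination: charge localisation next to S+ and the twist of the 4-substituted doubly cis diene (which keeps C5 and the C6–O bond out of conjugation with the ylide) are expected to secure the first two, the weak base and the poor silyloxide leaving group the last.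

Step 14
Reactants: 26 the macrocyclic epoxy lactone
Product: 30 (1R,2Z,4E,6S,7S,8S,10S)-15-[(tert-butyldiphenylsilyl)oxy]-1,10-epoxy-8-[(triethylsilyl)oxy]germacra-2,4,11(13)-trien-6,12-olide, via lithium enolate 27 (not isolated), via Mannich base 28 (not isolated), via trimethylammonium iodide 29 (not isolated)
Conditions: LDA, THF, −78 °C; CH2=NMe2+ I−, −78 → 0 °C; then MeI, rt; then aq. NaHCO3, EtOAc, rt
Reagents that add atoms: dimethyl(methylidene)ammonium iodide (Eschenmoser's salt), C=[N+](C)C.[I-]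
Why: Mannich aminomethylation of the lactone enolate, quaternisation and Hofmann-type elimination is the standard α-methylenation of butyrolactones, and no stereocentre is at risk because C7 cannot be enolised from C11.

Step 15
Reactants: 30 the α-methylene lactone
Product: 31 (1R,2Z,4E,6S,7R,8S,10S)-15-[(tert-butyldiphenylsilyl)oxy]-1,10-epoxy-8-hydroxygermacra-2,4,11(13)-trien-6,12-olide
Conditions: HF·pyridine, pyridine, THF, 0 °C
Reagents that add atoms: none
Why: Buffered HF·pyridine should cleave the secondary triethylsilyl ether much faster than the primary tert-butyldiphenylsilyl ether and is mild enough for the dienyl oxirane.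

Step 16
Reactants: 32 (2E)-but-2-enal
Product: 33 (2Z)-2-iodobut-2-enal
Conditions: I2, K2CO3, DMAP (cat.), THF/H2O, rt
Reagents that add atoms: iodine, II
Why: Baylis–Hillman-type α-iodination (conjugate addition of DMAP, iodination, elimination) should give the α-iodoenal with iodine cis to the methyl group.

Step 17
Reactants: 33 (2Z)-2-iodobut-2-enal
Product: 34 (2Z)-2-iodobut-2-en-1-ol
Conditions: NaBH4, CeCl3·7H2O, MeOH, 0 °C
Reagents that add atoms: none
Why: Luche 1,2-reduction of the enal leaves the iodoalkene and its geometry untouched.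

Step 18
Reactants: 34 (2Z)-2-iodobut-2-en-1-ol
Product: 35 tert-butyl{[(2Z)-2-iodobut-2-en-1-yl]oxy}dimethylsilane
Conditions: TBSCl, imidazole, CH2Cl2, rt
Reagents that add atoms: tert-butyl(chloro)dimethylsilane, CC(C)(C)[Si](C)(C)Cl
Why: Routine silylation of a primary alcohol.

Step 19
Reactants: 35 the silylated iodoalkene
Product: 37 (2Z)-2-({[tert-butyl(dimethyl)silyl]oxy}methyl)but-2-enoic acid, via vinyllithium 36 (not isolated)
Conditions: t-BuLi (2 equiv), Et2O, −78 °C; then CO2, −78 °C → rt; cold dilute HCl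
Reagents that add atoms: carbon dioxide, O=C=O
Why: Iodine–lithium exchange and carboxylation both retain alkene geometry, so the carboxyl group ends cis to the methyl group as in the target side chain.

Step 20
Reactants: 31 the C8 alcohol; 37 the protected side-chain acid
Product: 39 (1R,2Z,4E,6S,7R,8S,10S)-15-[(tert-butyldiphenylsilyl)oxy]-8-{[(2Z)-2-({[tert-butyl(dimethyl)silyl]oxy}methyl)but-2-enoyl]oxy}-1,10-epoxygermacra-2,4,11(13)-trien-6,12-olide, via mixed anhydride 38 (not isolated)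
Conditions: 37, 2,4,6-Cl3C6H2COCl, Et3N, PhMe, rt; then 31, PhMe, 70 °C (no DMAP)
Reagents that add atoms: none
Why: Yamaguchi-type mixed-anhydride esterification without a nucleophilic catalyst, in which the alcohol attacks the less hindered acyl group and neither the addition–elimination that isomerises Z-2-alkylbut-2-enoates nor alkoxide-induced translactonisation to O8 can occur.

Step 21
Reactants: 39 the bis-silyl ester
Product: 40 (1R,2Z,4E,6S,7R,8S,10S)-1,10-epoxy-15-hydroxy-8-{[(2Z)-2-(hydroxymethyl)but-2-enoyl]oxy}germacra-2,4,11(13)-trien-6,12-olide (CNP0293319.3)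
Conditions: TBAF buffered with AcOH, THF, 0 °C → rt
Reagents that add atoms: none
Why: Fluoride cleavage of both primary silyl ethers under acetic acid buffering should spare the α-methylene lactone, the ester and the oxirane.

**Compound list**

1 | 3-methylbut-3-en-1-ol | CC(=C)CCO | starting material
2 | 3-methylbut-3-enal | CC(=C)CC=O | intermediate
3 | (4R)-4-benzyl-1,3-oxazolidin-2-one | O=C1OC[C@@H](Cc2ccccc2)N1 | starting material
4 | pent-4-enoyl chloride | C=CCCC(=O)Cl | starting material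
5 | (4R)-4-benzyl-3-(pent-4-enoyl)-1,3-oxazolidin-2-one | C=CCCC(=O)N1[C@H](Cc2ccccc2)COC1=O | intermediate
6 | Z dibutylboron enolate of 5 | C=CC/C=C(\OB(CCCC)CCCC)N1[C@H](Cc2ccccc2)COC1=O | intermediate
7 | (4R)-4-benzyl-3-[(2R,3S)-3-hydroxy-5-methyl-2-(prop-2-en-1-yl)hex-5-enoyl]-1,3-oxazolidin-2-one | C=CC[C@H]([C@@H](O)CC(C)=C)C(=O)N1[C@H](Cc2ccccc2)COC1=O | intermediate
8 | (2R,3S)-3-hydroxy-N-methoxy-N,5-dimethyl-2-(prop-2-en-1-yl)hex-5-enamide | C=CC[C@H]([C@@H](O)CC(C)=C)C(=O)N(C)OC | intermediate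
9 | (2R,3S)-N-methoxy-N,5-dimethyl-2-(prop-2-en-1-yl)-3-[(triethylsilyl)oxy]hex-5-enamide | C=CC[C@H]([C@@H](O[Si](CC)(CC)CC)CC(C)=C)C(=O)N(C)OC | intermediate
10 | tert-butyl(diphenyl)(prop-2-yn-1-yloxy)silane | C#CCO[Si](C(C)(C)C)(c1ccccc1)c1ccccc1 | starting material
11 | lithium acetylide of 10 | [Li]C#CCO[Si](C(C)(C)C)(c1ccccc1)c1ccccc1 | intermediate
12 | (5R,6S)-1-[(tert-butyldiphenylsilyl)oxy]-8-methyl-5-(prop-2-en-1-yl)-6-[(triethylsilyl)oxy]non-8-en-2-yn-4-one | C=CC[C@H]([C@@H](O[Si](CC)(CC)CC)CC(C)=C)C(=O)C#CCO[Si](C(C)(C)C)(c1ccccc1)c1ccccc1 | intermediate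
13 | (4R,5S,6S)-1-[(tert-butyldiphenylsilyl)oxy]-8-methyl-5-(prop-2-en-1-yl)-6-[(triethylsilyl)oxy]non-8-en-2-yn-4-ol | C=CC[C@H]([C@@H](O[Si](CC)(CC)CC)CC(C)=C)[C@@H](O)C#CCO[Si](C(C)(C)C)(c1ccccc1)c1ccccc1 | intermediate
14 | sodium cyclic alkoxy(vinyl)alanate from 13 (five-membered O–Al–C4=C5–C6 ring, two 2-methoxyethoxy ligands on Al) | C=CC[C@H]([C@@H](O[Si](CC)(CC)CC)CC(C)=C)[C@H]1O[Al-](OCCOC)(OCCOC)C(CO[Si](C(C)(C)C)(c2ccccc2)c2ccccc2)=C1.[Na+] | intermediate
15 | (2Z,4R,5S,6S)-1-[(tert-butyldiphenylsilyl)oxy]-2-iodo-8-methyl-5-(prop-2-en-1-yl)-6-[(triethylsilyl)oxy]nona-2,8-dien-4-ol | C=CC[C@H]([C@@H](O[Si](CC)(CC)CC)CC(C)=C)[C@@H](O)/C=C(\I)CO[Si](C(C)(C)C)(c1ccccc1)c1ccccc1 | intermediate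
16 | (4S,5R)-5-{(1Z)-3-[(tert-butyldiphenylsilyl)oxy]-2-iodoprop-1-en-1-yl}-4-{(1S)-3-oxo-1-[(triethylsilyl)oxy]butyl}oxolan-2-ol (anomer mixture) | CC(=O)C[C@H](O[Si](CC)(CC)CC)[C@H]1CC(O)O[C@H]1/C=C(\I)CO[Si](C(C)(C)C)(c2ccccc2)c2ccccc2 | intermediate
17 | (4S,5R)-5-{(1Z)-3-[(tert-butyldiphenylsilyl)oxy]-2-iodoprop-1-en-1-yl}-4-{(1S)-3-oxo-1-[(triethylsilyl)oxy]butyl}oxolan-2-one | CC(=O)C[C@H](O[Si](CC)(CC)CC)[C@H]1CC(=O)O[C@H]1/C=C(\I)CO[Si](C(C)(C)C)(c2ccccc2)c2ccccc2 | intermediate
18 | prop-2-yn-1-ol | C#CCO | starting material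
19 | lithium cyclic alkoxy(vinyl)dihydridoalanate from 18 | [Li+].[H][Al-]1([H])OCC=C1 | intermediate
20 | (2Z)-3-(tributylstannyl)prop-2-en-1-ol | OC/C=C\[Sn](CCCC)(CCCC)CCCC | intermediate
21 | (4S,5S)-5-[(1E,3Z)-2-{[(tert-butyldiphenylsilyl)oxy]methyl}-5-hydroxypenta-1,3-dien-1-yl]-4-{(1S)-3-oxo-1-[(triethylsilyl)oxy]butyl}oxolan-2-one | CC(=O)C[C@H](O[Si](CC)(CC)CC)[C@H]1CC(=O)O[C@H]1/C=C(CO[Si](C(C)(C)C)(c2ccccc2)c2ccccc2)\C=C/CO | intermediate
22 | (4S,5S)-5-[(1E,3Z)-5-bromo-2-{[(tert-butyldiphenylsilyl)oxy]methyl}penta-1,3-dien-1-yl]-4-{(1S)-3-oxo-1-[(triethylsilyl)oxy]butyl}oxolan-2-one | CC(=O)C[C@H](O[Si](CC)(CC)CC)[C@H]1CC(=O)O[C@H]1/C=C(CO[Si](C(C)(C)C)(c2ccccc2)c2ccccc2)\C=C/CBr | intermediate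
23 | 1-[(2Z,4E)-4-{[(tert-butyldiphenylsilyl)oxy]methyl}-5-[(2S,3S)-5-oxo-3-{(1S)-3-oxo-1-[(triethylsilyl)oxy]butyl}oxolan-2-yl]penta-2,4-dien-1-yl]thiolan-1-ium tetrafluoroborate | CC(=O)C[C@H](O[Si](CC)(CC)CC)[C@H]1CC(=O)O[C@H]1/C=C(CO[Si](C(C)(C)C)(c2ccccc2)c2ccccc2)\C=C/C[S+]1CCCC1.F[B-](F)(F)F | intermediate
24 | sulfonium ylide of 23 (carbanion at C1) | CC(=O)C[C@H](O[Si](CC)(CC)CC)[C@H]1CC(=O)O[C@H]1/C=C(CO[Si](C(C)(C)C)(c2ccccc2)c2ccccc2)\C=C/[CH-][S+]1CCCC1 | intermediate
25 | macrocyclic betaine (C10 alkoxide, C1 thiolanium; ten-membered ring closed) | C1C(=O)O[C@H]2/C=C(CO[Si](C(C)(C)C)(c3ccccc3)c3ccccc3)\C=C/[C@H]([S+]3CCCC3)[C@@](C)([O-])C[C@H](O[Si](CC)(CC)CC)[C@@H]12 | intermediate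
26 | (1R,2Z,4E,6S,7S,8S,10S)-15-[(tert-butyldiphenylsilyl)oxy]-1,10-epoxy-8-[(triethylsilyl)oxy]germacra-2,4-dien-6,12-olide | C1C(=O)O[C@H]2/C=C(CO[Si](C(C)(C)C)(c3ccccc3)c3ccccc3)\C=C/[C@H]3O[C@@]3(C)C[C@H](O[Si](CC)(CC)CC)[C@@H]12 | intermediate
27 | lithium enolate of lactone 26 | C1=C(O[Li])O[C@H]2/C=C(CO[Si](C(C)(C)C)(c3ccccc3)c3ccccc3)\C=C/[C@H]3O[C@@]3(C)C[C@H](O[Si](CC)(CC)CC)[C@@H]12 | intermediate
28 | 11-[(dimethylamino)methyl] derivative of 26 (C11 configuration not defined; it is lost in the next event) | CN(C)CC1C(=O)O[C@H]2/C=C(CO[Si](C(C)(C)C)(c3ccccc3)c3ccccc3)\C=C/[C@H]3O[C@@]3(C)C[C@H](O[Si](CC)(CC)CC)[C@@H]12 | intermediate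
29 | 11-[(trimethylammonio)methyl] iodide of 26 (C11 configuration not defined) | C[N+](C)(C)CC1C(=O)O[C@H]2/C=C(CO[Si](C(C)(C)C)(c3ccccc3)c3ccccc3)\C=C/[C@H]3O[C@@]3(C)C[C@H](O[Si](CC)(CC)CC)[C@@H]12.[I-] | intermediate
30 | (1R,2Z,4E,6S,7S,8S,10S)-15-[(tert-butyldiphenylsilyl)oxy]-1,10-epoxy-8-[(triethylsilyl)oxy]germacra-2,4,11(13)-trien-6,12-olide | C=C1C(=O)O[C@H]2/C=C(CO[Si](C(C)(C)C)(c3ccccc3)c3ccccc3)\C=C/[C@H]3O[C@@]3(C)C[C@H](O[Si](CC)(CC)CC)[C@@H]12 | intermediate
31 | (1R,2Z,4E,6S,7R,8S,10S)-15-[(tert-butyldiphenylsilyl)oxy]-1,10-epoxy-8-hydroxygermacra-2,4,11(13)-trien-6,12-olide | C=C1C(=O)O[C@H]2/C=C(CO[Si](C(C)(C)C)(c3ccccc3)c3ccccc3)\C=C/[C@H]3O[C@@]3(C)C[C@H](O)[C@@H]12 | intermediate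
32 | (2E)-but-2-enal | C/C=C/C=O | starting material
33 | (2Z)-2-iodobut-2-enal | C/C=C(\I)C=O | intermediate
34 | (2Z)-2-iodobut-2-en-1-ol | C/C=C(\I)CO | intermediate
35 | tert-butyl{[(2Z)-2-iodobut-2-en-1-yl]oxy}dimethylsilane | C/C=C(\I)CO[Si](C)(C)C(C)(C)C | intermediate
36 | vinyllithium from 35 (lithium cis to the methyl group) | C/C=C(\[Li])CO[Si](C)(C)C(C)(C)C | intermediate
37 | (2Z)-2-({[tert-butyl(dimethyl)silyl]oxy}methyl)but-2-enoic acid | C/C=C(\C(=O)O)CO[Si](C)(C)C(C)(C)C | intermediate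
38 | mixed anhydride of 37 with 2,4,6-trichlorobenzoic acid | C/C=C(\C(=O)OC(=O)c1c(Cl)cc(Cl)cc1Cl)CO[Si](C)(C)C(C)(C)C | intermediate
39 | (1R,2Z,4E,6S,7R,8S,10S)-15-[(tert-butyldiphenylsilyl)oxy]-8-{[(2Z)-2-({[tert-butyl(dimethyl)silyl]oxy}methyl)but-2-enoyl]oxy}-1,10-epoxygermacra-2,4,11(13)-trien-6,12-olide | C=C1C(=O)O[C@H]2/C=C(CO[Si](C(C)(C)C)(c3ccccc3)c3ccccc3)\C=C/[C@H]3O[C@@]3(C)C[C@H](OC(=O)/C(=C\C)CO[Si](C)(C)C(C)(C)C)[C@@H]12 | intermediate
40 | (1R,2Z,4E,6S,7R,8S,10S)-1,10-epoxy-15-hydroxy-8-{[(2Z)-2-(hydroxymethyl)but-2-enoyl]oxy}germacra-2,4,11(13)-trien-6,12-olide (CNP0293319.3) | C=C1C(=O)O[C@H]2/C=C(CO)\C=C/[C@H]3O[C@@]3(C)C[C@H](OC(=O)/C(=C\C)CO)[C@@H]12 | target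

**Count and risks**

Total steps: 21. Longest linear sequence: 15 steps (steps 2–9, 11–15, 20, 21).

Steps most likely to fail:

1. Step 13 (new ring closure). The ylide may oligomerise, may lose the allylic C6 carboxylate by vinylogous elimination, may rearrange after deprotonation on the thiolane ring, or may add to the wrong ketone face, giving the wrong oxirane diastereomer. Fallback with known chemistry, from dienol 21 back to 26: MnO2 oxidation (CH2Cl2, rt) should give the keto dienal F1. Pinacol macrocyclisation with low-valent titanium (TiCl3(DME)1.5, Zn–Cu, DME, slow addition) would then form the C1–C10 bond as the 1,10-diol F2. The (1S,10S) isomer is the one that leads on and would have to be separated from others. Mitsunobu-type cyclodehydration (PPh3, DIAD, PhMe) activates the secondary C1 hydroxyl and closes the oxirane with inversion at C1, returning to 26.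

2. Step 8 (hydroalumination–iodination). The vinylalanate carries the silyloxy group β to aluminium and may eliminate to an allene, or hydride delivery may be incomplete. Fallback from propargylic alcohol 13 back to 15: ruthenium-catalysed trans-hydrosilylation ([Cp*Ru(MeCN)3]PF6, BnMe2SiH, CH2Cl2, 0 °C) should place silicon on the alkyne carbon distal to the hydroxyl and give the vinylsilane F3. Iododesilylation with retention (NIS, hexafluoroisopropanol, 0 °C) then returns to vinyl iodide 15.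

3. Step 11 (Stille coupling). Transmetalation at the hindered iodoalkene may be slow, with protodestannylation of 20 or erosion of the cis geometry of the labile dienol. Fallback from 17 and 18 back to 21: Sonogashira coupling (PdCl2(PPh3)2, CuI, i-Pr2NH, THF, rt) should give the enynol F4. Z-selective semi-reduction of the conjugated alkyne with Zn(Cu/Ag) in MeOH/H2O then rejoins the route at dienol 21.

**Further compounds**

F1 | step 13 | (4S,5S)-5-[(1E,3Z)-2-{[(tert-butyldiphenylsilyl)oxy]methyl}-5-oxopenta-1,3-dien-1-yl]-4-{(1S)-3-oxo-1-[(triethylsilyl)oxy]butyl}oxolan-2-one | CC(=O)C[C@H](O[Si](CC)(CC)CC)[C@H]1CC(=O)O[C@H]1/C=C(CO[Si](C(C)(C)C)(c2ccccc2)c2ccccc2)\C=C/C=O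
F2 | step 13 | (1S,2Z,4E,6S,7S,8S,10S)-15-[(tert-butyldiphenylsilyl)oxy]-1,10-dihydroxy-8-[(triethylsilyl)oxy]germacra-2,4-dien-6,12-olide | C1C(=O)O[C@H]2/C=C(CO[Si](C(C)(C)C)(c3ccccc3)c3ccccc3)\C=C/[C@H](O)[C@@](C)(O)C[C@H](O[Si](CC)(CC)CC)[C@@H]12
F3 | step 8 | (2Z,4R,5S,6S)-2-[benzyl(dimethyl)silyl]-1-[(tert-butyldiphenylsilyl)oxy]-8-methyl-5-(prop-2-en-1-yl)-6-[(triethylsilyl)oxy]nona-2,8-dien-4-ol | C=CC[C@H]([C@@H](O[Si](CC)(CC)CC)CC(C)=C)[C@@H](O)/C=C(\[Si](C)(C)Cc1ccccc1)CO[Si](C(C)(C)C)(c1ccccc1)c1ccccc1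
F4 | step 11 | (4S,5S)-5-[(1E)-2-{[(tert-butyldiphenylsilyl)oxy]methyl}-5-hydroxypent-1-en-3-yn-1-yl]-4-{(1S)-3-oxo-1-[(triethylsilyl)oxy]butyl}oxolan-2-one | CC(=O)C[C@H](O[Si](CC)(CC)CC)[C@H]1CC(=O)O[C@H]1/C=C(CO[Si](C(C)(C)C)(c2ccccc2)c2ccccc2)\C#CCO
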